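All runs are calculated on assumed constants; noise was put on by code.

At −20 °C a closed flask of substrate and reagent has been followed since Wednesday, and I must say what it holds at 40 h and which option to take then.

| setting | Wednesday's | Friday's | flask |
|---|---|---|---|
| substrate | 0.11 M | 0.17 M | 0.11 M |
| reagent | 0.275 M | 0.275 M | 0.275 M |
| temperature | −20 °C | −35 °C | −20 °C |
| remark | the very flask that is asked about, followed so far | run made earlier |  |
| time |  |  | 40 h |

- Wednesday's (time / h: bis adduct / %, substrate / %): 2.00: 24.6, 11.2; 6.00: 26.8, 1.0; 12.0: 28.1, 0; 20.0: 27.6, 1.4; 25.0: 26.7, 0.6; 30.0: 26.6, 1.0
- Friday's (time / h: bis adduct / %, substrate / %): 0.500: 1.8, 86.4; 1.00: 6.6, 73.3; 1.33: 10.4, 67.9; 2.00: 14.5, 59.3; 3.00: 20.3, 49.5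

(each reading ± 1 percentage point)

- north: at 40 h take out 90% of the by-product then present, then wait 20 h
- east: at 40 h add reagent, 100% of the amount charged, then wait 20 h
- north-east: change nothing and wait 20 h more
- south-west: at 40 h raise the temperature by 20 K, then wait 20 h

1. bis adduct, in percent of the substrate first charged, at 40 h
2. the option that brings most further bis adduct ("none" if no option brings more than 2 percentage points) (north / east / north-east / south-west / none)
3. bis adduct present, in percent of the substrate first charged, after north-east
4. bis adduct present, in percent of the substrate first charged, after south-west

- what is added takes up no volume worth counting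

Friday's run looks like Wednesday's, with the same reagent, but the two are read at different ages. I replace each substrate curve by one mean exponential through one reading. Wednesday's gives a time constant of 0.914 h and the colder Friday's gives 4.27 h. So Friday's run stops at 3.00 h, short of one time constant, and its bis adduct per substrate consumed is still climbing, to a reading of 40.2%. Wednesday's flask is read from 6.00 h on, 6.56 time constants in, and there I replace the curve by its mean:

mean bis adduct ÷ mean substrate consumed = 27.4%

standard error of the mean ≈ 0.45 percentage points

This is the bis share, bis adduct as a part of the substrate consumed. The reading farthest above it lies 0.72 points off, less than the scatter, so the mean loses nothing I can see. Wednesday's share at 2.00 h already reads 27.7%, with 11.2% of the substrate still unreacted.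

I therefore expect 27.4% at 40 h, and no gain from waiting, reagent or removal, since the share stood level while reagent and by-product were still changing. The one colder reading, Friday's 40.2%, stands above the share, but it comes from an unfinished run with another substrate charge, so I give no number for south-west and name no best option.

The forecast gives 27% now, 27% after north-east, 23% after south-west, and east as best, holding that "Adding reagent pushes the equilibrium". We part on east, from which I expect no gain.

The flask gives 27.3%, 27.1% after north-east and 33.7% after south-west. The best option is south-west, at 6.4 points, against −0.23 points for east.

    substrate + reagent → mono adduct + by-product (k = 0.00220 /M/s, Ea = 64.0 kJ/mol)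
    reagent + mono adduct → bis adduct + by-product (k = 0.00410 /M/s, Ea = 59.0 kJ/mol)
    bis adduct → over-reaction product (k = 4.30 × 10⁻⁷ /s, Ea = 86.0 kJ/mol)
    bis adduct ⇌ isomer of the product (K = 2.60, k = 6.30 × 10⁻⁴ /s, Ea = 77.0 kJ/mol, ΔH = −22.0 kJ/mol)
    (constants at −20 °C)

Bis adduct and isomer of the product exchange with a time constant of 0.318 h, far shorter than 40 h. The half-life of bis adduct by loss to over-reaction product is 19 d, long against that time. After south-west the flask stands above the bis share. The repeat of this flask at −35 °C, with 1.3% of its substrate left, ends at a bis share of 17.1%, below Wednesday's 27.4%.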